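**Zero of scale.** In a one-step world, with no crossing of hands, a racemate consumed to the end gives racemic product. In the north flask, product excess beyond the leftover substrate gap therefore counts crossing through the racemization catalyst.

all flasks: free catalyst 2.5 mM; racemization catalyst 38 mM
- north: left-handed substrate 0.25 M; right-handed substrate 0.25 M; partner 1 M; the very flask that is asked about, followed so far
- south-west: left-handed substrate 0.38 M; right-handed substrate 0.38 M; partner 1 M; run made earlier
- flask: left-handed substrate 0.25 M; right-handed substrate 0.25 M; partner 1.00 M; time 10 d

| run | time / d | left-handed substrate / % | right-handed substrate / % |
|---|---|---|---|
| north | 0.833 | 3 | 6 |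
| north | 1.67 | 2 | 3 |
| north | 2.50 | 2 | 5 |
| north | 3.00 | 2 | 2 |
| north | 4.00 | 1 | 2 |
| south-west | 0.333 | 11 | 19 |
| south-west | 1.04 | 5 | 7 |
| south-west | 1.67 | 5 | 7 |
| south-west | 3.00 | 7 | 5 |
| south-west | 4.00 | 5 | 5 |

(scatter of a reading: 1.5 percentage points)

* part of the left-handed substrate and right-handed substrate charged together that has reacted at 10 d
* excess of left-handed product over right-handed product in the product at 10 d
* excess of right-handed substrate over left-handed substrate among what is left of the two at 10 d

- free catalyst is single-handed; left-handed substrate and right-handed substrate are mirror images of each other, charged as a racemate, each of them at the stated concentration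
- the numbers in the tables scatter with a standard deviation of 1.5 percentage points
- on the list of suspects stand: partner + racemization catalyst -> spent catalyst; free catalyst <-> dormant form; partner + free catalyst + left-handed substrate -> free catalyst + left-handed product; partner -> decomposed reagent; left-handed substrate + racemization catalyst <-> right-handed substrate + racemization catalyst; partner + free catalyst + right-handed substrate -> free catalyst + right-handed product
- an excess is below zero if the other one leads

**First instants.** The left-handed substrate goes first: the south-west flask holds 11% of it against 19% of the right-handed substrate at 0.333 d. Both hands share partner and catalyst, so the ratio of the logarithms of their fractions left reads as the selectivity factor, 1.56. Crossing refills the left-handed substrate, so this scattered reading may stand below the factor.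

**The middle.** The north flask keeps 3% of left-handed and 6% of right-handed substrate at 0.833 d, so most product is already made. Product from a racemic pool carries the factor minus one over the factor plus one; this racemic-pool excess reads 22.0%.

**The end.** The north flask holds 1% and 2% at 4.00 d, level within the scatter. This reckoning therefore expects a substrate excess near zero and a product excess near 22.0%.

**The forecast.** It gives 98% reacted, a product excess of 10% (range 5% to 17%) and a substrate excess of 5%. Its ground: racemization feeds the left-handed substrate from the right-handed substrate, so “product excess should exceed the residual-substrate balance”. Its product excess stands lower than the reckoning above.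

**The result.** The north flask gives 97.1% reacted, a product excess of 35.4% and a substrate excess of 0%.

    partner + racemization catalyst → spent catalyst (k = 4.68 × 10⁻⁶ M⁻¹ s⁻¹)
    free catalyst ⇌ dormant form (K = 2.17, k = 4.00 × 10⁻⁶ s⁻¹)
    partner + free catalyst + left-handed substrate → free catalyst + left-handed product (k = 0.0516 M⁻² s⁻¹)
    partner → decomposed reagent (k = 8.56 × 10⁻⁶ s⁻¹)
    left-handed substrate + racemization catalyst ⇌ right-handed substrate + racemization catalyst, rate k5*[racemization catalyst]*[left-handed substrate] forward; the back reaction follows from the equilibrium constant (k = 9.51 × 10⁻⁴ M⁻¹ s⁻¹)
    partner + free catalyst + right-handed substrate → free catalyst + right-handed product (k = 0.0169 M⁻² s⁻¹)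

**The excess.** Conversion and substrate excess agree with the forecast within the tolerance, but the product excess lies 25 percentage points above it, at 1.61 times the racemic-pool excess. The neighbouring flask has [racemization catalyst] at 0.0095 M, a quarter of the charge. Its substrates also end level, at 2.06% and 2.07%. It holds 58.7% of left-handed product against 37.2% of right-handed product, an excess of 22.4%, which is 1.02 times the racemic-pool excess.

All runs are calculated with made-up constants.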